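Numbering: C1 (guaiacyl-bearing ether carbon), O2, C3 (ether CH2), C4 and C5 (ring fusion, C5 beside the lactone carbonyl C6), O7, C8 (syringyl-bearing lactone carbon). The lactone ring is read as a cyclobutanone (C4, C5, C6, C8) with O7 inserted beside benzylic C8, and the fusion bond C4–C5 as the alkene of an (S)-2-aryl-2,5-dihydrofuran (C1, O2, C3, C4, C5). One keteniminium [2+2] cycloaddition of a syringylacetamide onto that alkene forms C5–C6 and C4–C8, closes the four-membered ring cis-fused and sets C4, C5 and C8 from the Heck-derived centre C1; Baeyer–Villiger oxidation and desilylation finish. Precursors: the TBS-protected dihydrofuran and the TBS-protected N,N-dimethylamide.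

Key step: step 7

Abbreviations: guaiacyl = 4-hydroxy-3-methoxyphenyl; syringyl = 4-hydroxy-3,5-dimethoxyphenyl; TBS = tert-butyldimethylsilyl.

Assumption (step 4): the sense of induction is carried over from the parent arylation of 2,3-dihydrofuran, where the (S)-configured tert-butyl phosphinooxazoline gives the (R)-2-aryl-2,5-dihydrofuran. The (R)-ligand is therefore specified for the (S)-dihydrofuran; the CIP order O > aryl > vinyl at C1 is the same in both cases.

Design remark: both phenols travel as TBS ethers. These should be inert to Tf2O/collidine and to peracid, and they keep the syringyl ring electron-rich, which the later benzylic migration needs. They leave together under acid-buffered fluoride, the one deprotection that does not expose the para-hydroxybenzylic C1–O2 and C8–O7 bonds to base. In the key step the amide is kept in excess over Tf2O, so that no free anhydride or strong acid meets the benzylic, allylic ether of the dihydrofuran.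

Step 1
Reactants: 1 vanillin (4-hydroxy-3-methoxybenzaldehyde)
Product: 2 4-[(tert-butyldimethylsilyl)oxy]-3-methoxybenzaldehyde
Conditions: TBSCl, imidazole, DMF, 25 °C
Reagents that add atoms: tert-butyldimethylsilyl chloride (TBSCl), CC(C)(C)[Si](C)(C)Cl
Why: Phenol silylation with TBSCl/imidazole is fast on the unhindered hydroxyl and gives an ether that should survive every later step and leave with buffered fluoride.

Step 2
Reactants: 2 4-[(tert-butyldimethylsilyl)oxy]-3-methoxybenzaldehyde
Product: 4 4-[(tert-butyldimethylsilyl)oxy]-3-methoxyphenol, via aryl formate 3 (not isolated)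
Conditions: mCPBA, CH2Cl2, 25 °C; then Et3N, MeOH, 0 °C
Reagents that add atoms: 3-chloroperoxybenzoic acid (mCPBA), O=C(OO)c1cccc(Cl)c1
Why: Baeyer–Villiger oxidation in its Dakin-type sense: in the tetrahedral peracid adduct of this para-oxygenated benzaldehyde the electron-rich aryl group migrates in preference to hydrogen, and the labile formate 3 is methanolysed by a weak amine base that should leave the aryl silyl ether untouched.

Step 3
Reactants: 4 4-[(tert-butyldimethylsilyl)oxy]-3-methoxyphenol
Product: 5 4-[(tert-butyldimethylsilyl)oxy]-3-methoxyphenyl trifluoromethanesulfonate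
Conditions: Tf2O, pyridine, CH2Cl2, 0 °C
Reagents that add atoms: trifluoromethanesulfonic anhydride (Tf2O), O=S(=O)(OS(=O)(=O)C(F)(F)F)C(F)(F)F
Why: O-Sulfonylation of the only free hydroxyl gives the aryl triflate that the cationic Heck pathway requires.

Step 4
Reactants: 5 4-[(tert-butyldimethylsilyl)oxy]-3-methoxyphenyl trifluoromethanesulfonate; 6 2,3-dihydrofuran (4 equiv)
Product: 7 (S)-2-{4-[(tert-butyldimethylsilyl)oxy]-3-methoxyphenyl}-2,5-dihydrofuran
Conditions: Pd2(dba)3 (tris(dibenzylideneacetone)dipalladium, 1.5 mol %), (R)-4-tert-butyl-2-[2-(diphenylphosphanyl)phenyl]-4,5-dihydrooxazole ((R)-t-Bu-PHOX, 6 mol %), i-Pr2NEt, THF, 70 °C, sealed vessel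
Reagents that add atoms: none
Why: Asymmetric intermolecular Heck reaction: the cationic arylpalladium triflate adds across the enol ether with the aryl group on the oxygen-bearing carbon, syn β-hydride elimination is possible only away from that carbon, and the P,N-ligand releases the 2,5-dihydrofuran without re-insertion, so the ligand-controlled face of insertion sets C1 as S and the double bond stays at C4=C5.

Step 5
Reactants: 8 4-hydroxy-3,5-dimethoxyphenylacetic acid
Product: 9 2-(4-hydroxy-3,5-dimethoxyphenyl)-N,N-dimethylacetamide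
Conditions: EDC·HCl, HOBt, Me2NH (2 M in THF), CH2Cl2, 0 °C to 25 °C
Reagents that add atoms: dimethylamine, CNC
Why: Carbodiimide/HOBt amide coupling; the phenol, flanked by two methoxy groups, is too hindered to compete with dimethylamine for the activated acid.

Step 6
Reactants: 9 2-(4-hydroxy-3,5-dimethoxyphenyl)-N,N-dimethylacetamide
Product: 10 2-{4-[(tert-butyldimethylsilyl)oxy]-3,5-dimethoxyphenyl}-N,N-dimethylacetamide
Conditions: TBSCl, imidazole, DMF, 40 °C
Reagents that add atoms: tert-butyldimethylsilyl chloride (TBSCl), CC(C)(C)[Si](C)(C)Cl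
Why: Silylation of the hindered syringyl hydroxyl masks the only site in 9 that Tf2O would otherwise sulfonylate.

Step 7
Reactants: 7 (S)-2-{4-[(tert-butyldimethylsilyl)oxy]-3-methoxyphenyl}-2,5-dihydrofuran (1.0 equiv); 10 2-{4-[(tert-butyldimethylsilyl)oxy]-3,5-dimethoxyphenyl}-N,N-dimethylacetamide (1.5 equiv)
Product: 13 (1S,2S,5R,6S)-2-{4-[(tert-butyldimethylsilyl)oxy]-3-methoxyphenyl}-6-{4-[(tert-butyldimethylsilyl)oxy]-3,5-dimethoxyphenyl}-3-oxabicyclo[3.2.0]heptan-7-one (cis-fused; syringyl exo), via keteniminium triflate 11 (not isolated), via cyclobutaniminium triflate 12 (not isolated)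
Conditions: Tf2O (1.4 equiv) added over 1 h to 7, 10 and 2,4,6-collidine (1.8 equiv), ClCH2CH2Cl, 80 °C; then H2O, 60 °C
Reagents that add atoms: water, O
Why: Tf2O O-activates amide 10 and collidine removes the benzylic α-proton to give keteniminium triflate 11, whose sp carbon C6 is attacked by the C4=C5 π bond (C5–C6) while the enamine-type carbon C8 closes on the developing cation at C4 (C4–C8), and water then hydrolyses iminium 12 to the ketone. This is the known keteniminium–alkene [2+2] cycloaddition of tertiary amides with unactivated cis-alkenes. The cyclobutane (C4, C5, C6, C8) closes by this asynchronous two-bond annulation on one face of the ring alkene, so the ring fusion can only be cis. C4 and C5 are set by approach of 11 to the face of the dihydrofuran opposite to the C1 aryl group, and C8 should be set under thermodynamic control, because collidine equilibrates the α-aryl iminium through its enamine to the exo aryl on the convex face. The step needs the orientation C6 to C5 and C8 to C4: the substituted terminus C8 should prefer the alkene carbon remote from C1, and positive charge in the transition state is better placed on C4 (beside the CH2 C3) than on C5 (beside C1 with its oxygen and aryl carbon), but this bias is modest and is the one real risk of the route. Slow addition of Tf2O to an excess of amide and collidine keeps free anhydride and strong acid away from the benzylic, allylic C1–O2 bond and from the silyl ethers.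

Step 8
Reactants: 13 (1S,2S,5R,6S)-2-{4-[(tert-butyldimethylsilyl)oxy]-3-methoxyphenyl}-6-{4-[(tert-butyldimethylsilyl)oxy]-3,5-dimethoxyphenyl}-3-oxabicyclo[3.2.0]heptan-7-one
Product: 14 (3S,3aR,6S,6aS)-6-{4-[(tert-butyldimethylsilyl)oxy]-3-methoxyphenyl}-3-{4-[(tert-butyldimethylsilyl)oxy]-3,5-dimethoxyphenyl}tetrahydro-1H,3H-furo[3,4-c]furan-1-one
Conditions: mCPBA, NaHCO3, CH2Cl2, 0 °C
Reagents that add atoms: 3-chloroperoxybenzoic acid (mCPBA), O=C(OO)c1cccc(Cl)c1
Why: Baeyer–Villiger ring expansion of a strained cyclobutanone: in the peracid adduct the benzylic C8 with its electron-rich aryl group should migrate in preference to C5 (a secondary carbon deactivated by the β-oxygen O2), with retention at C8, so O7 enters between C6 and C8, and strain release should let the ketone react before the peracid touches the arenes.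

Step 9
Reactants: 14 (3S,3aR,6S,6aS)-6-{4-[(tert-butyldimethylsilyl)oxy]-3-methoxyphenyl}-3-{4-[(tert-butyldimethylsilyl)oxy]-3,5-dimethoxyphenyl}tetrahydro-1H,3H-furo[3,4-c]furan-1-one
Product: 15 (3S,3aR,6S,6aS)-6-(4-hydroxy-3-methoxyphenyl)-3-(4-hydroxy-3,5-dimethoxyphenyl)tetrahydro-1H,3H-furo[3,4-c]furan-1-one (target, CNP0142585.1)
Conditions: TBAF, AcOH (1:1), THF, 0 °C
Reagents that add atoms: none
Why: Fluoride desilylation of both aryl silyl ethers; acetic acid keeps the freed phenols protonated, so neither can expel the benzylic oxygen at C1 or C8 as a quinone methide or open the lactone.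

Compound list
1 | vanillin (4-hydroxy-3-methoxybenzaldehyde) | COc1cc(C=O)ccc1O | starting material
2 | 4-[(tert-butyldimethylsilyl)oxy]-3-methoxybenzaldehyde | COc1cc(C=O)ccc1O[Si](C)(C)C(C)(C)C | intermediate
3 | 4-[(tert-butyldimethylsilyl)oxy]-3-methoxyphenyl formate | COc1cc(OC=O)ccc1O[Si](C)(C)C(C)(C)C | intermediate (not isolated)
4 | 4-[(tert-butyldimethylsilyl)oxy]-3-methoxyphenol | COc1cc(O)ccc1O[Si](C)(C)C(C)(C)C | intermediate
5 | 4-[(tert-butyldimethylsilyl)oxy]-3-methoxyphenyl trifluoromethanesulfonate | COc1cc(OS(=O)(=O)C(F)(F)F)ccc1O[Si](C)(C)C(C)(C)C | intermediate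
6 | 2,3-dihydrofuran | C1=COCC1 | starting material
7 | (S)-2-{4-[(tert-butyldimethylsilyl)oxy]-3-methoxyphenyl}-2,5-dihydrofuran | COc1cc([C@H]2OCC=C2)ccc1O[Si](C)(C)C(C)(C)C | intermediate
8 | 4-hydroxy-3,5-dimethoxyphenylacetic acid | COc1cc(CC(=O)O)cc(OC)c1O | starting material
9 | 2-(4-hydroxy-3,5-dimethoxyphenyl)-N,N-dimethylacetamide | CN(C)C(=O)Cc1cc(OC)c(O)c(OC)c1 | intermediate
10 | 2-{4-[(tert-butyldimethylsilyl)oxy]-3,5-dimethoxyphenyl}-N,N-dimethylacetamide | CN(C)C(=O)Cc1cc(OC)c(O[Si](C)(C)C(C)(C)C)c(OC)c1 | intermediate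
11 | N-{2-[4-(tert-butyldimethylsilyloxy)-3,5-dimethoxyphenyl]ethenylidene}-N-methylmethanaminium triflate (keteniminium triflate) | C[N+](C)=C=Cc1cc(OC)c(O[Si](C)(C)C(C)(C)C)c(OC)c1.[O-]S(=O)(=O)C(F)(F)F | intermediate (not isolated)
12 | N,N-dimethyliminium triflate of ketone 13, same configuration (cyclobutaniminium triflate) | COc1cc([C@H]2OC[C@H]3[C@@H]2C(=[N+](C)C)[C@@H]3c2cc(OC)c(O[Si](C)(C)C(C)(C)C)c(OC)c2)ccc1O[Si](C)(C)C(C)(C)C.[O-]S(=O)(=O)C(F)(F)F | intermediate (not isolated)
13 | (1S,2S,5R,6S)-2-{4-[(tert-butyldimethylsilyl)oxy]-3-methoxyphenyl}-6-{4-[(tert-butyldimethylsilyl)oxy]-3,5-dimethoxyphenyl}-3-oxabicyclo[3.2.0]heptan-7-one | COc1cc([C@H]2OC[C@H]3[C@@H]2C(=O)[C@@H]3c2cc(OC)c(O[Si](C)(C)C(C)(C)C)c(OC)c2)ccc1O[Si](C)(C)C(C)(C)C | intermediate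
14 | (3S,3aR,6S,6aS)-6-{4-[(tert-butyldimethylsilyl)oxy]-3-methoxyphenyl}-3-{4-[(tert-butyldimethylsilyl)oxy]-3,5-dimethoxyphenyl}tetrahydro-1H,3H-furo[3,4-c]furan-1-one | COc1cc([C@H]2OC[C@H]3[C@@H]2C(=O)O[C@@H]3c2cc(OC)c(O[Si](C)(C)C(C)(C)C)c(OC)c2)ccc1O[Si](C)(C)C(C)(C)C | intermediate
15 | (3S,3aR,6S,6aS)-6-(4-hydroxy-3-methoxyphenyl)-3-(4-hydroxy-3,5-dimethoxyphenyl)tetrahydro-1H,3H-furo[3,4-c]furan-1-one | COc1cc([C@H]2OC[C@H]3[C@@H]2C(=O)O[C@@H]3c2cc(OC)c(O)c(OC)c2)ccc1O | target

Total steps: 9 (four to the dihydrofuran, two to the amide, three from their union).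
Longest linear sequence: 7 steps (1 → 2 → 4 → 5 → 7 → 13 → 14 → 15).

Steps most likely to fail

Step 7. The keteniminium ion may add in the reverse orientation (C6 to C4, C8 to C5), or the cationic reagent may acylate the guaiacyl ring or open the C1–O2 bond instead of adding to the alkene. Any reagent that adds across C4=C5 of 7 meets the same near-symmetry, so the fallback leaves the cycloaddition and fixes the constitution by the choice of coupling partners. It sets out from 1: Knoevenagel–Doebner condensation with malonic acid (pyridine, piperidine, 90 °C) gives ferulic acid F1. F1 in excess and purchased sinapyl alcohol F2 are then oxidised together (horseradish peroxidase, H2O2, aqueous acetone, pH 5). Radical coupling at the two side-chain β-carbons forms C4–C5, and the bis(quinone methide) closes twice, the carboxyl group (C6) onto C8 and the primary hydroxyl (on C3) onto C1, to give the racemic all-exo lactone F3. Preparative chromatography on a chiral stationary phase returns to the route at 15. This coupling is expected to be low-yielding, with homo-dimers to remove, but it needs no protecting groups and cannot give the regioisomeric skeleton.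

Step 4. Oxidative addition of the electron-rich triflate may be slow, with erosion of enantioselectivity or drift of the double bond to the 2,3-dihydrofuran isomer. The fallback sets out from 2: vinylmagnesium bromide (THF, −78 °C) gives the racemic allylic alcohol F4. Lipase-catalysed acetylation (Candida antarctica lipase B, vinyl acetate, toluene, 30 °C) should remove the (R)-enantiomer as its acetate, following the empirical preference of lipases for secondary alcohols with a large aryl and a medium vinyl group, and leave the (S)-alcohol F5. O-Allylation (NaH, allyl bromide, THF, 0 °C) gives the diene ether F6, and ring-closing metathesis with second-generation Grubbs catalyst (CH2Cl2, 40 °C) closes the ring and returns at 7.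

Step 8. C5 may migrate instead of C8 in the peracid adduct, or the peracid may attack the electron-rich arenes. The fallback sets out from 13 and replaces the 1,2-shift by cleavage and re-closure. Soft enolisation (TMSOTf, Et3N, CH2Cl2, 0 °C) towards the benzylic side gives the aryl-conjugated silyl enol ether F7 (C6=C8). Ozonolysis (O3, CH2Cl2/MeOH, −78 °C, stopped with an indicator dye; then Me2S) and aqueous work-up give the keto acid F8, with the carboxyl C6 on C5 and the aryl ketone C8 on C4. NaBH4 (MeOH, 0 °C) gives the hydroxy acid F9, which lactonises with pyridinium p-toluenesulfonate (CH2Cl2, 25 °C) and returns at 14, with O7 necessarily on C8. If the hydride delivers the epimeric carbinol, the ring is closed under Mitsunobu conditions instead, which inverts C8.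

Further compounds
F1 | step 7 | ferulic acid, (E)-3-(4-hydroxy-3-methoxyphenyl)prop-2-enoic acid | COc1cc(/C=C/C(=O)O)ccc1O
F2 | step 7 | sinapyl alcohol (purchased), 4-[(E)-3-hydroxyprop-1-enyl]-2,6-dimethoxyphenol | COc1cc(/C=C/CO)cc(OC)c1O
F3 | step 7 | racemic 15 (15 together with its enantiomer, all-exo) | COc1cc([C@H]2OC[C@H]3[C@@H]2C(=O)O[C@@H]3c2cc(OC)c(O)c(OC)c2)ccc1O.COc1cc([C@@H]2OC[C@@H]3[C@H]2C(=O)O[C@H]3c2cc(OC)c(O)c(OC)c2)ccc1O
F4 | step 4 | racemic 1-{4-[(tert-butyldimethylsilyl)oxy]-3-methoxyphenyl}prop-2-en-1-ol | COc1cc(C(O)C=C)ccc1O[Si](C)(C)C(C)(C)C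
F5 | step 4 | (S)-1-{4-[(tert-butyldimethylsilyl)oxy]-3-methoxyphenyl}prop-2-en-1-ol | COc1cc([C@H](C=C)O)ccc1O[Si](C)(C)C(C)(C)C
F6 | step 4 | (S)-allyl 1-{4-[(tert-butyldimethylsilyl)oxy]-3-methoxyphenyl}prop-2-enyl ether | COc1cc([C@H](C=C)OCC=C)ccc1O[Si](C)(C)C(C)(C)C
F7 | step 8 | trimethylsilyl enol ether of 13 (C6=C8), (1S,2S,5S)-configured | COc1cc([C@H]2OC[C@H]3[C@@H]2C(O[Si](C)(C)C)=C3c2cc(OC)c(O[Si](C)(C)C(C)(C)C)c(OC)c2)ccc1O[Si](C)(C)C(C)(C)C
F8 | step 8 | (2S,3S,4R)-2-{4-[(tert-butyldimethylsilyl)oxy]-3-methoxyphenyl}-4-{4-[(tert-butyldimethylsilyl)oxy]-3,5-dimethoxybenzoyl}tetrahydrofuran-3-carboxylic acid | COc1cc([C@H]2OC[C@H](C(=O)c3cc(OC)c(O[Si](C)(C)C(C)(C)C)c(OC)c3)[C@@H]2C(=O)O)ccc1O[Si](C)(C)C(C)(C)C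
F9 | step 8 | hydroxy acid from F8 with an (S)-configured benzylic carbinol at C8 | COc1cc([C@H]2OC[C@H]([C@H](O)c3cc(OC)c(O[Si](C)(C)C(C)(C)C)c(OC)c3)[C@@H]2C(=O)O)ccc1O[Si](C)(C)C(C)(C)C
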